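**Retrosynthetic overview**

1. The strategy rests on the oxolane ring O1–C2(aryl)–C3(CH3)–C4(CH3)(OH)–C5(aryl) (locants used in the discussion, not those of the IUPAC names). Its two methyl-bearing carbons C3 and C4 are neighbours, and become the β- and α-carbons of a butenolide when C5 is the lactone carbonyl and C2 the aryl-bearing γ-carbon.
2. Target 17 ⇒ bis-benzyl ether 16 (debenzylation) ⇒ hemiketal 14 (C5–H from Et3SiH/BF3·OEt2) ⇒ α-hydroxy lactone 11 (C5–aryl from aryllithium 13) ⇒ dimethyl lactone 9 (C4–O by enolate hydroxylation).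
3. Key disconnection: both C–CH3 bonds of 9 are made in one pot on butenolide 6, C3–CH3 from Me2CuLi and C4–CH3 from MeI. The C2 centre steers C3, C3 steers the C4 hydroxyl, and C4 and C3 steer C5.
4. Butenolide 6 ⇒ propargylic alcohol 4 (cis-semihydrogenation, lactonisation) ⇒ O-benzylvanillin 1 and methyl propiolate 2 (asymmetric alkynylation).
5. Ring order: only one ring is built, the five-membered O1–C5 ring. It is closed as the butenolide in step 2 and kept to the end.

Key step: step 3

Assumption: the (S,S) antipode of ProPhenol is taken to give the R carbinol 4 from an aryl aldehyde. The sense is to be checked on 4 by Mosher ester analysis, and the (R,R) ligand is used instead if it proves opposite.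

**Route**

Step 1
Reactants: 1 4-(benzyloxy)-3-methoxybenzaldehyde (O-benzylvanillin); 2 methyl propiolate
Product: 4 methyl (R)-4-[4-(benzyloxy)-3-methoxyphenyl]-4-hydroxybut-2-ynoate, via alkynylzinc 3 (not isolated)
Conditions: (S,S)-ProPhenol (10 mol%), Ph3P=O (20 mol%), Me2Zn (3 equiv), 2 (3 equiv), toluene, 0 to 4 °C; aq. NH4Cl
Reagents that add atoms: none
Why: Zinc–ProPhenol asymmetric alkynylation of an aldehyde: Me2Zn metalates 2 to alkynylzinc 3, which is transferred to one face of the aldehyde bound in the chiral dinuclear zinc pocket, so the ligand sets the carbinol centre as R, and aryl aldehydes with methyl propiolate are standard partners for this reaction.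

Step 2
Reactants: 4 methyl (R)-4-[4-(benzyloxy)-3-methoxyphenyl]-4-hydroxybut-2-ynoate
Product: 6 (S)-5-[4-(benzyloxy)-3-methoxyphenyl]furan-2(5H)-one, via Z-hydroxy enoate 5 (not isolated)
Conditions: H2 (1 atm), Pd/CaCO3 poisoned with Pb(OAc)2 (Lindlar catalyst), quinoline, EtOAc, rt, stopped after one equivalent of H2; filter; PPTS (cat.), CH2Cl2, rt
Reagents that add atoms: none
Why: Lindlar cis-semihydrogenation stops at Z-enoate 5, whose hydroxyl then attacks the cis ester (lactonisation, 5-exo-trig) with loss of methanol; the carbinol C–O bond is not broken, so the centre keeps its geometry and is named S in 6 only because the CIP ranks of aryl and the unsaturated carbon are exchanged, and the poisoned catalyst leaves the benzyl ether and the benzylic C–O bond alone.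

Step 3
Reactants: 6 (S)-5-[4-(benzyloxy)-3-methoxyphenyl]furan-2(5H)-one; 7 iodomethane
Product: 9 (3S,4S,5S)-5-[4-(benzyloxy)-3-methoxyphenyl]-3,4-dimethyloxolan-2-one, via lithium enolate 8 (not isolated)
Conditions: MeLi (3.0 equiv), CuI (1.5 equiv), Et2O, 0 °C; then 6, Et2O/THF, −78 °C; then HMPA, 7 (excess), −78 to −20 °C; aq. NH4Cl/NH3
Reagents that add atoms: lithium dimethylcuprate Me2CuLi, [Li+].C[Cu-]C (made in the flask from methyllithium, [Li]C, and CuI)
Why: Me2CuLi forms a π-complex with the enoate of 6 and, through a β-cuprio enolate and reductive elimination, makes the β-C–CH3 bond and lithium enolate 8, which HMPA activates for SN2 C-methylation by 7 to make the α-C–CH3 bond. The closest known reaction type is the tandem Gilman-cuprate conjugate addition and enolate alkylation of γ-substituted butenolides; no ring is closed, the lactone ring of 6 is carried through. The new β-stereocentre (C3 of the overview numbering, 4S in 9) is controlled by the γ-aryl stereocentre: on the nearly flat five-membered ring the aryl group covers one face and the cuprate attacks the other, which gives the trans aryl/methyl relation. The new α-stereocentre (3S in 9) is controlled by the fresh β-methyl, anti to which 7 approaches, but its configuration is not needed because step 4 makes this carbon planar again, so both α-epimers can be taken on. The step needs 1,4-addition in preference to 1,2-addition and to γ-deprotonation, which would racemise 6; the soft and weakly basic cuprate at −78 °C secures this, and the γ C–O bond, held near the plane of the enoate, is poorly aligned for reductive ring opening.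

Step 4
Reactants: 9 (3S,4S,5S)-5-[4-(benzyloxy)-3-methoxyphenyl]-3,4-dimethyloxolan-2-one
Product: 11 (3S,4R,5S)-5-[4-(benzyloxy)-3-methoxyphenyl]-3-hydroxy-3,4-dimethyloxolan-2-one, via potassium enolate 10 (not isolated)
Conditions: KN(SiMe3)2 (1.3 equiv), THF, −78 °C; 3-phenyl-2-(phenylsulfonyl)oxaziridine (1.5 equiv), −78 °C; aq. NH4Cl
Reagents that add atoms: 3-phenyl-2-(phenylsulfonyl)oxaziridine, O=S(=O)(N1OC1c1ccccc1)c1ccccc1
Why: Enolate oxidation with an N-sulfonyloxaziridine (Davis hydroxylation): the base gives the planar tetrasubstituted enolate 10 and the oxaziridine oxygen should enter anti to the neighbouring β-methyl group (1,2-induction), which puts the hydroxyl trans to that methyl and the two methyls cis, whichever α-epimer of 9 is used.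

Step 5
Reactants: 11 (3S,4R,5S)-5-[4-(benzyloxy)-3-methoxyphenyl]-3-hydroxy-3,4-dimethyloxolan-2-one; 12 1-(benzyloxy)-4-bromo-2-methoxybenzene
Product: 14 (3S,4R,5S)-2,5-bis[4-(benzyloxy)-3-methoxyphenyl]-3,4-dimethyloxolane-2,3-diol (both C2 anomers), via aryllithium 13 (not isolated)
Conditions: 12 (2.6 equiv), n-BuLi (2.5 equiv), THF, −78 °C; then 11, −78 °C; aq. NH4Cl at −78 °C
Reagents that add atoms: none
Why: Bromine–lithium exchange followed by addition of an aryllithium to a lactone carbonyl: the first equivalent of 13 deprotonates the tertiary hydroxyl, the second adds to the carbonyl, whose α-carbon is quaternary and cannot enolise, and the chelated tetrahedral lithium alkoxide should persist at −78 °C until the quench, which limits double addition; no existing stereocentre is touched and the new hemiketal centre is erased in step 6.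

Step 6
Reactants: 14 (3S,4R,5S)-2,5-bis[4-(benzyloxy)-3-methoxyphenyl]-3,4-dimethyloxolane-2,3-diol (both C2 anomers)
Product: 16 (2R,3S,4R,5S)-2,5-bis[4-(benzyloxy)-3-methoxyphenyl]-3,4-dimethyloxolan-3-ol, via oxocarbenium ion 15 (not isolated)
Conditions: Et3SiH (5 equiv), BF3·OEt2 (2 equiv), CH2Cl2, −78 °C; aq. NaHCO3 at −78 °C
Reagents that add atoms: none
Why: Ionic hydrogenation of a cyclic hemiketal: BF3 ionises the anomeric hydroxyl to the aryl-stabilised oxocarbenium ion 15 and the silane should deliver hydride to the face anti to the two cis methyl groups and syn to the small C4 hydroxyl (overview numbering; inside attack on the envelope that keeps the C3 methyl, the C2 aryl and the C4 oxygen pseudo-equatorial), which places the new aryl group cis to the C4 methyl and trans to the other aryl, while −78 °C keeps the benzylic ring C–O bonds from ionising.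

Step 7
Reactants: 16 (2R,3S,4R,5S)-2,5-bis[4-(benzyloxy)-3-methoxyphenyl]-3,4-dimethyloxolan-3-ol
Product: 17 (2R,3S,4R,5S)-2,5-bis(4-hydroxy-3-methoxyphenyl)-3,4-dimethyloxolan-3-ol (CNP0234919.4)
Conditions: H2 (1 atm), 10% Pd/C, EtOAc/MeOH, rt, stopped at full debenzylation
Reagents that add atoms: none
Why: Catalytic hydrogenolysis of the two aryl benzyl ethers: O-benzyl phenols are cleaved far faster than the ring benzylic C–O bonds of a 2,5-diaryloxolane, and the tertiary alcohol and the four stereocentres are not involved.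

**Compound list**

1 | 4-(benzyloxy)-3-methoxybenzaldehyde (O-benzylvanillin) | COc1cc(C=O)ccc1OCc1ccccc1 | starting material
2 | methyl propiolate | C#CC(=O)OC | starting material
3 | methyl 3-(methylzincio)prop-2-ynoate (alkynylzinc, not isolated) | C[Zn]C#CC(=O)OC | intermediate
4 | methyl (R)-4-[4-(benzyloxy)-3-methoxyphenyl]-4-hydroxybut-2-ynoate | COc1cc([C@@H](O)C#CC(=O)OC)ccc1OCc1ccccc1 | intermediate
5 | methyl (2Z,4S)-4-[4-(benzyloxy)-3-methoxyphenyl]-4-hydroxybut-2-enoate (not isolated) | COc1cc([C@@H](O)/C=C\C(=O)OC)ccc1OCc1ccccc1 | intermediate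
6 | (S)-5-[4-(benzyloxy)-3-methoxyphenyl]furan-2(5H)-one | COc1cc([C@H]2OC(=O)C=C2)ccc1OCc1ccccc1 | intermediate
7 | iodomethane | CI | starting material
8 | lithium enolate of (4S,5S)-5-[4-(benzyloxy)-3-methoxyphenyl]-4-methyloxolan-2-one (not isolated) | [Li+].COc1cc([C@H]2OC([O-])=C[C@@H]2C)ccc1OCc1ccccc1 | intermediate
9 | (3S,4S,5S)-5-[4-(benzyloxy)-3-methoxyphenyl]-3,4-dimethyloxolan-2-one | COc1cc([C@H]2OC(=O)[C@@H](C)[C@@H]2C)ccc1OCc1ccccc1 | intermediate
10 | potassium enolate of 9 (not isolated) | [K+].COc1cc([C@H]2OC([O-])=C(C)[C@@H]2C)ccc1OCc1ccccc1 | intermediate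
11 | (3S,4R,5S)-5-[4-(benzyloxy)-3-methoxyphenyl]-3-hydroxy-3,4-dimethyloxolan-2-one | COc1cc([C@H]2OC(=O)[C@@](C)(O)[C@@H]2C)ccc1OCc1ccccc1 | intermediate
12 | 1-(benzyloxy)-4-bromo-2-methoxybenzene | COc1cc(Br)ccc1OCc1ccccc1 | starting material
13 | [4-(benzyloxy)-3-methoxyphenyl]lithium (not isolated) | [Li]c1ccc(OCc2ccccc2)c(OC)c1 | intermediate
14 | (3S,4R,5S)-2,5-bis[4-(benzyloxy)-3-methoxyphenyl]-3,4-dimethyloxolane-2,3-diol, both C2 anomers, in equilibrium with the open hydroxy ketone | COc1cc([C@H]2OC(O)(c3ccc(OCc4ccccc4)c(OC)c3)[C@@](C)(O)[C@@H]2C)ccc1OCc1ccccc1 | intermediate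
15 | (3S,4R,5S)-2,5-bis[4-(benzyloxy)-3-methoxyphenyl]-3-hydroxy-3,4-dimethyl-4,5-dihydro-3H-furan-1-ium (oxocarbenium ion, not isolated) | COc1cc([C@H]2[O+]=C(c3ccc(OCc4ccccc4)c(OC)c3)[C@@](C)(O)[C@@H]2C)ccc1OCc1ccccc1 | intermediate
16 | (2R,3S,4R,5S)-2,5-bis[4-(benzyloxy)-3-methoxyphenyl]-3,4-dimethyloxolan-3-ol | COc1cc([C@H]2O[C@H](c3ccc(OCc4ccccc4)c(OC)c3)[C@@](C)(O)[C@@H]2C)ccc1OCc1ccccc1 | intermediate
17 | (2R,3S,4R,5S)-2,5-bis(4-hydroxy-3-methoxyphenyl)-3,4-dimethyloxolan-3-ol | COc1cc([C@H]2O[C@H](c3ccc(O)c(OC)c3)[C@@](C)(O)[C@@H]2C)ccc1O | target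

**Step count**

Total: 7 steps. Longest linear sequence: 7 steps (1 → 4 → 6 → 9 → 11 → 14 → 16 → 17); aryllithium 13 is made in the flask in step 5.

**Steps most likely to fail**

Step 3. The copper-bound enolate 8 may alkylate slowly, so that proton exchange between 8 and 9 gives unmethylated and doubly methylated lactone. Excess organometallic may also remove the γ-hydrogen of 6 and erode the enantiopurity. The fallback separates the two bond formations. It sets out from 6: Me2CuLi in Et2O at −78 °C with a cold NH4Cl quench should give (4S,5S)-5-[4-(benzyloxy)-3-methoxyphenyl]-4-methyloxolan-2-one F1. This is purified and then deprotonated with LiN(SiMe3)2 in THF at −78 °C and methylated with 7, anti to the β-methyl. The fallback rejoins the route at 9.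

Step 6. Hydride may be delivered to the face of 15 that carries the two methyl groups. The Lewis acid may also ionise the benzylic ring C–O bonds (epimerisation at C2 or C5) or trigger a 1,2-shift from C4 to the cationic C5.

Step 5. The lithium alkoxide formed first may lower the electrophilicity of the neighbouring carbonyl so that the addition stalls. Alternatively the tetrahedral intermediate may open and take up a second aryl group. The fallback masks the hydroxyl. It sets out from 11: TMSOTf and 2,6-lutidine in CH2Cl2 should give (3S,4R,5S)-5-[4-(benzyloxy)-3-methoxyphenyl]-3,4-dimethyl-3-[(trimethylsilyl)oxy]oxolan-2-one F2. Addition of 13 (1.2 equiv, THF, −78 °C) should give (3S,4R,5S)-2,5-bis[4-(benzyloxy)-3-methoxyphenyl]-3,4-dimethyl-3-[(trimethylsilyl)oxy]oxolan-2-ol F3. Desilylation with Bu4NF/AcOH in THF at 0 °C rejoins the route at 14.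

**Further compounds**

F1 | step 3 | (4S,5S)-5-[4-(benzyloxy)-3-methoxyphenyl]-4-methyloxolan-2-one | COc1cc([C@H]2OC(=O)C[C@@H]2C)ccc1OCc1ccccc1
F2 | step 5 | (3S,4R,5S)-5-[4-(benzyloxy)-3-methoxyphenyl]-3,4-dimethyl-3-[(trimethylsilyl)oxy]oxolan-2-one | COc1cc([C@H]2OC(=O)[C@@](C)(O[Si](C)(C)C)[C@@H]2C)ccc1OCc1ccccc1
F3 | step 5 | (3S,4R,5S)-2,5-bis[4-(benzyloxy)-3-methoxyphenyl]-3,4-dimethyl-3-[(trimethylsilyl)oxy]oxolan-2-ol (both C2 anomers) | COc1cc([C@H]2OC(O)(c3ccc(OCc4ccccc4)c(OC)c3)[C@@](C)(O[Si](C)(C)C)[C@@H]2C)ccc1OCc1ccccc1
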